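**Strategy.** The methylene bridge is cut last, giving a 4-hydroxy-2-pyrone and a dihydrobenzofuran acylphloroglucinol. Everything rests on the dihydrofuran ring (O1, C2, C3, C3a, C7a): its C2 carries both O1 and an isopropenyl group, the signature of a 1,2-shift of O1 away from a CMe2 carbon. The precursor is therefore a six-membered (3R)-2,2-dimethylchroman-3-ol, built regiospecifically by a propargyl Claisen chromene synthesis, Jacobsen epoxidation and hydrogenolysis. On triflation O1 displaces the C3 leaving group through an oxiranium ion and a methyl proton is lost. One operation contracts pyran to furan, inverts C3 into (S)-C2 and creates the alkene. The ketone α-centre comes from (S)-2-methylbutanoic acid.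

Key step: step 7

Remark: read from the SMILES, C2 of the dihydrofuran is S and the α-carbon of the ketone is S. Benzofuran numbering (O1, C2, C3, C3a, C4–C7, C7a) and chroman numbering (O1, C2, C3, C4, C4a, C5–C8, C8a) are used throughout.

Step 1
Reactants: 1 phloroglucinol; 2 (S)-2-methylbutanoic acid
Product: 4 (2S)-2-methyl-1-(2,4,6-trihydroxyphenyl)butan-1-one, via acid chloride 3 (not isolated)
Conditions: 2, (COCl)2, cat. DMF, CH2Cl2, 0 °C to rt; then 1, AlCl3, CH2Cl2–PhNO2, 0 °C to rt; aq. HCl
Reagents that add atoms: none
Why: Friedel–Crafts C-acylation of the symmetric, highly activated arene should stop after one acylation because the chelated aryl ketone is deactivated; the (S) centre is imported from 2, and the low temperature is chosen to keep ketene formation and enolisation, the only racemisation channels, slow.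

Step 2
Reactants: 4 (2S)-2-methyl-1-(2,4,6-trihydroxyphenyl)butan-1-one
Product: 5 5-hydroxy-4-[(2S)-2-methylbutanoyl]benzene-1,3-diyl bis(2,2-dimethylpropanoate) (the 4,6-dipivalate of 4, with one chelated ortho OH left free)
Conditions: PivCl (2.1 equiv), Et3N, CH2Cl2, −10 to 0 °C
Reagents that add atoms: pivaloyl chloride, CC(C)(C)C(=O)Cl
Why: Selective O-acylation: the para hydroxyl and one ortho hydroxyl should be esterified, whereas the last one is tied into a six-membered hydrogen bond to the ketone and shielded from the bulky acyl chloride, so it stays free for step 3; pivalates are chosen because they are electron-poor (needed in step 7), too hindered to scramble and removable without acid.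

Step 3
Reactants: 5 dipivalate phenol; 6 3-chloro-3-methylbut-1-yne
Product: 7 5-[(2-methylbut-3-yn-2-yl)oxy]-4-[(2S)-2-methylbutanoyl]benzene-1,3-diyl bis(2,2-dimethylpropanoate) (aryl 1,1-dimethylpropargyl ether)
Conditions: DBU, cat. CuCl2·2H2O, MeCN, 0 °C
Reagents that add atoms: none
Why: Copper-catalysed propargylic substitution (O-alkylation through a copper-stabilised tertiary propargyl cation) is a known way to tertiary aryl propargyl ethers that also accepts acidic, hydrogen-bonded phenols, at a temperature at which DBU should neither enolise the hindered ketone nor cleave the pivalates.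

Step 4
Reactants: 7 aryl 1,1-dimethylpropargyl ether
Product: 10 2,2-dimethyl-8-[(2S)-2-methylbutanoyl]-2H-chromene-5,7-diyl bis(2,2-dimethylpropanoate), via allenylphenol 8 (not isolated), via ortho-quinone methide 9 (not isolated)
Conditions: o-dichlorobenzene, 160 °C
Reagents that add atoms: none
Why: Aromatic propargyl Claisen rearrangement to the only free ortho carbon, enolisation to 8, 1,5-hydrogen shift to 9 and oxa-6π electrocyclisation (the standard 2,2-dimethylchromene synthesis) fix the ring oxygen ortho to the ketone without a regioisomer and run in neutral medium, so the α-centre is safe.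

Step 5
Reactants: 10 chromene
Product: 11 (3R,4R)-3,4-epoxy-2,2-dimethyl-8-[(2S)-2-methylbutanoyl]chroman-5,7-diyl bis(2,2-dimethylpropanoate)
Conditions: (R,R)-Mn(salen)Cl (Jacobsen catalyst, 5 mol %), mCPBA, NMO, CH2Cl2, −78 °C
Reagents that add atoms: mCPBA, OOC(=O)c1cccc(Cl)c1
Why: Jacobsen–Katsuki epoxidation has its best substrates in cis-alkenes of the 2,2-dimethylchromene class with an electron-poor arene: the (R,R)-catalyst should deliver oxygen to the face that gives the (3R,4R)-epoxide under catalyst control, the remote (S) centre having no say, and the buffered low-temperature protocol spares esters and ketone.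

Step 6
Reactants: 11 (3R,4R)-epoxide
Product: 12 (3R)-3-hydroxy-2,2-dimethyl-8-[(2S)-2-methylbutanoyl]chroman-5,7-diyl bis(2,2-dimethylpropanoate)
Conditions: H2 (1 atm), 10% Pd/C, EtOAc, rt
Reagents that add atoms: none
Why: Hydrogenolysis cleaves the benzylic C4–O bond of the epoxide and leaves the C3–O bond untouched, so 3R is retained, and the twisted di-ortho-substituted ketone and the aryl esters should be inert at 1 atm.

Step 7
Reactants: 12 (3R)-chroman-3-ol
Product: 15 (2S)-7-[(2S)-2-methylbutanoyl]-2-(prop-1-en-2-yl)-2,3-dihydro-1-benzofuran-4,6-diyl bis(2,2-dimethylpropanoate), via triflate 13 (not isolated), via oxiranium triflate 14 (not isolated)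
Conditions: Tf2O, 2,6-lutidine, CH2Cl2, −78 °C to rt
Reagents that add atoms: none
Why: Tf2O esterifies the hindered C3–OH to 13; in the half-chair conformer with C3–OTf pseudo-equatorial this bond is antiperiplanar to the ring bond C2–O1, so a lone pair of O1 expels triflate from the rear (3-exo-tet) to give the bicyclic aryloxiranium ion 14, whose tertiary C2–O1 bond then breaks while lutidine takes an antiperiplanar methyl proton, leaving O1 on the former C3 and turning CMe2 into the isopropenyl group. The closest known reaction type is the stereospecific ring contraction of tetrahydropyran-3-yl sulfonates, pyranoside 2-sulfonates and 2,2-dimethylchroman-3-ols by a 1,2-shift of the ring oxygen. The five-membered ring (O1, C2, C3, C3a, C7a of 15) is closed in the 3-exo-tet event and is released from the six-membered ring when the old O1–CMe2 bond is cut, so no separate cyclisation is needed. The only new stereocentre, C2 of 15, is the old C3: an unassisted secondary cation next to a quaternary carbon is out of reach, so ionisation must be assisted from the rear and (3R) should be translated into (2S) by one inversion. The oxygen shift has to beat 1,2-shifts of H-4 or of a C2 methyl group, aryl (C4a) participation and E2 return to chromene 10: the two pivalates and the ketone make the arene electron-poor and so take the stabilisation away from a C4 benzylic cation or a phenonium ion while barely touching O1 (they sit meta to C8a), and the hindered base and non-nucleophilic counter-ion leave no bimolecular exit. The exocyclic alkene rather than the tetrasubstituted enol ether is secured because the C–H bond on the oxiranium ring cannot become antiperiplanar to the breaking C–O bond.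

Step 8
Reactants: 15 dipivalate of the dihydrobenzofuran
Product: 16 (2S)-1-[(2S)-4,6-dihydroxy-2-(prop-1-en-2-yl)-2,3-dihydro-1-benzofuran-7-yl]-2-methylbutan-1-one
Conditions: K2CO3, MeOH, 0 °C to rt; then aq. NH4Cl
Reagents that add atoms: none
Why: Base-mediated transesterification removes the two aryl pivalates, which are activated by the ortho/para ketone; the first phenoxide turns the ketone into a vinylogous carboxylate that no longer enolises, so the α-centre holds, and the allylic aryl ether at C2 and the alkene are inert to carbonate.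

Step 9
Reactants: 17 pentan-3-one
Product: 18 3-(trimethylsilyloxy)pent-2-ene (E/Z mixture)
Conditions: TMSOTf, Et3N, CH2Cl2, 0 °C
Reagents that add atoms: TMSOTf, C[Si](C)(C)OS(=O)(=O)C(F)(F)F
Why: Soft enolisation and O-silylation of a symmetric ketone raises no regiochemical question, and both alkene isomers converge in step 10.

Step 10
Reactants: 18 silyl enol ether; 19 malonyl dichloride
Product: 21 6-ethyl-4-hydroxy-5-methyl-2H-pyran-2-one, via diketo acid chloride 20 (not isolated)
Conditions: Et2O, −78 °C to rt
Reagents that add atoms: none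
Why: In this known pyrone synthesis from silyl enol ethers and malonyl dichloride, C-acylation with loss of TMSCl gives 20, whose diketone enol oxygen is acylated by the second acid chloride (6-exo-trig lactonisation), and the product tautomerises to the 4-hydroxy-2-pyrone with ethyl at C6 and methyl at C5.

Step 11
Reactants: 16 dihydroxy-dihydrobenzofuran ketone; 21 pyrone; 22 Eschenmoser's salt (N,N-dimethylmethyleneiminium iodide)
Product: 25 target, 3-({(2S)-4,6-dihydroxy-7-[(2S)-2-methylbutanoyl]-2-(prop-1-en-2-yl)-2,3-dihydro-1-benzofuran-5-yl}methyl)-6-ethyl-4-hydroxy-5-methyl-2H-pyran-2-one, via Mannich base 23 (not isolated), via methylenepyrandione 24 (not isolated)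
Conditions: 21, 22, MeCN, rt; then 16, NaOAc, 50 °C
Reagents that add atoms: none
Why: A Mannich reaction at C3 of the pyrone gives 23, loss of dimethylamine gives the strongly electrophilic methylene-dione 24, and Friedel–Crafts-type Michael addition by C5 of 16, the only free and doubly OH-activated aromatic carbon, forges the bridge; no free formaldehyde is present, which should hold back self-coupling of 16, and no stereocentre is touched.

**Compound list**

1 | phloroglucinol | Oc1cc(O)cc(O)c1 | starting material
2 | (S)-2-methylbutanoic acid | OC(=O)[C@@H](C)CC | starting material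
3 | (S)-2-methylbutanoyl chloride | ClC(=O)[C@@H](C)CC | intermediate
4 | (2S)-2-methyl-1-(2,4,6-trihydroxyphenyl)butan-1-one | Oc1cc(O)c(C(=O)[C@@H](C)CC)c(O)c1 | intermediate
5 | 5-hydroxy-4-[(2S)-2-methylbutanoyl]benzene-1,3-diyl dipivalate | CC(C)(C)C(=O)Oc1cc(O)c(C(=O)[C@@H](C)CC)c(OC(=O)C(C)(C)C)c1 | intermediate
6 | 3-chloro-3-methylbut-1-yne | C#CC(C)(C)Cl | starting material
7 | aryl 1,1-dimethylpropargyl ether of 5 | C#CC(C)(C)Oc1cc(OC(=O)C(C)(C)C)cc(OC(=O)C(C)(C)C)c1C(=O)[C@@H](C)CC | intermediate
8 | ortho-(3-methylbuta-1,2-dienyl)phenol | CC(C)=C=Cc1c(O)c(C(=O)[C@@H](C)CC)c(OC(=O)C(C)(C)C)cc1OC(=O)C(C)(C)C | intermediate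
9 | ortho-quinone methide (3-methylbut-2-enylidene dienone) | CC(C)=CC=C1C(=O)C(C(=O)[C@@H](C)CC)=C(OC(=O)C(C)(C)C)C=C1OC(=O)C(C)(C)C | intermediate
10 | 2,2-dimethyl-8-[(2S)-2-methylbutanoyl]-2H-chromene-5,7-diyl dipivalate | CC1(C)C=Cc2c(OC(=O)C(C)(C)C)cc(OC(=O)C(C)(C)C)c(C(=O)[C@@H](C)CC)c2O1 | intermediate
11 | (3R,4R)-3,4-epoxychroman dipivalate | CC1(C)[C@@H]2O[C@@H]2c3c(OC(=O)C(C)(C)C)cc(OC(=O)C(C)(C)C)c(C(=O)[C@@H](C)CC)c3O1 | intermediate
12 | (3R)-3-hydroxy-2,2-dimethylchroman dipivalate | CC1(C)[C@H](O)Cc2c(OC(=O)C(C)(C)C)cc(OC(=O)C(C)(C)C)c(C(=O)[C@@H](C)CC)c2O1 | intermediate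
13 | (3R)-chroman-3-yl triflate | CC1(C)[C@H](OS(=O)(=O)C(F)(F)F)Cc2c(OC(=O)C(C)(C)C)cc(OC(=O)C(C)(C)C)c(C(=O)[C@@H](C)CC)c2O1 | intermediate
14 | bicyclic aryloxiranium triflate (O1 bridging C2 and C3) | CC1(C)[C@@H]2Cc3c(OC(=O)C(C)(C)C)cc(OC(=O)C(C)(C)C)c(C(=O)[C@@H](C)CC)c3[O+]12.[O-]S(=O)(=O)C(F)(F)F | intermediate
15 | (2S)-2-isopropenyl-7-[(2S)-2-methylbutanoyl]-2,3-dihydrobenzofuran-4,6-diyl dipivalate | C=C(C)[C@@H]1Cc2c(OC(=O)C(C)(C)C)cc(OC(=O)C(C)(C)C)c(C(=O)[C@@H](C)CC)c2O1 | intermediate
16 | (2S)-1-[(2S)-4,6-dihydroxy-2-isopropenyl-2,3-dihydrobenzofuran-7-yl]-2-methylbutan-1-one | C=C(C)[C@@H]1Cc2c(O)cc(O)c(C(=O)[C@@H](C)CC)c2O1 | intermediate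
17 | pentan-3-one | CCC(=O)CC | starting material
18 | 3-(trimethylsilyloxy)pent-2-ene (E/Z) | CC=C(CC)O[Si](C)(C)C | intermediate
19 | malonyl dichloride | ClC(=O)CC(=O)Cl | starting material
20 | 4-methyl-3,5-dioxoheptanoyl chloride | CCC(=O)C(C)C(=O)CC(=O)Cl | intermediate
21 | 6-ethyl-4-hydroxy-5-methyl-2H-pyran-2-one | CCc1oc(=O)cc(O)c1C | intermediate
22 | Eschenmoser's salt | C=[N+](C)C.[I-] | starting material
23 | 3-[(dimethylamino)methyl]-6-ethyl-4-hydroxy-5-methyl-2H-pyran-2-one (formed as hydroiodide) | CCc1oc(=O)c(CN(C)C)c(O)c1C | intermediate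
24 | 6-ethyl-5-methyl-3-methylidene-2H-pyran-2,4(3H)-dione | CCC1=C(C)C(=O)C(=C)C(=O)O1 | intermediate
25 | target CNP0261501.1 | C=C(C)[C@@H]1Cc2c(O)c(Cc3c(O)c(C)c(CC)oc3=O)c(O)c(C(=O)[C@@H](C)CC)c2O1 | target

**Total step count:** 11. **Longest linear sequence:** 9 (steps 1–8 and 11).

**Steps most likely to fail**

1. Step 7. Ionisation may take place from the conformer with a pseudo-axial triflate, in which H-4 or a C2 methyl group migrates instead of O1, or the base may induce elimination back to the chromene. The fallback sets out from 12 and comes back at 15. It splits the contraction into capture and dehydration.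
   - Alcohol 12 is converted with ClCH2SO2Cl and pyridine into the (3R)-chloromethanesulfonate F1.
   - F1 is solvolysed without amine base in CaCO3-buffered aqueous dioxane at about 60 °C. The same rear-side oxygen shift occurs, and the bridged ion is intercepted by water at its tertiary carbon to give the ring-contracted tertiary alcohol (2S)-2-(2-hydroxypropan-2-yl)dihydrobenzofuran dipivalate F2.
   - A separate, known regioselective dehydration of this alcohol type (SOCl2, pyridine, 0 °C) then gives 15.

2. Step 11. The pyrone may self-couple through 24, and the bridge may scramble by reversible retro-Michael cleavage. The fallback sets out from 16 and 21 and comes back at 25, with the roles of the partners reversed.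
   - Compound 16 alone is aminomethylated at C5 with Eschenmoser's salt to the aryl Mannich base F3, which is isolated.
   - Heating F3 with 21 in dioxane expels dimethylamine and gives an ortho-quinone methide of the phloroglucinol. This is trapped at C3 of the pyrone, so no electrophilic pyrone species is ever present.

3. Step 1. The configuration at the α-carbon may be partly lost by ketene formation from 3 or by Lewis-acid-promoted enolisation of the product chelate. The fallback sets out from 1 and 2 and comes back at 4, and replaces the electrophilic acylation by an aryllithium addition.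
   - Compound 1 is converted (MOMCl, iPr2NEt) into 1,3,5-tris(methoxymethoxy)benzene F4.
   - Acid 2 is converted (CDI, MeNHOMe·HCl) into the Weinreb amide (S)-N-methoxy-N,2-dimethylbutanamide F5.
   - Lithiation of F4 (n-BuLi, THF, 0 °C) and addition to F5 gives, through a stable chelated tetrahedral adduct, the tris-MOM ketone F6.
   - HCl in MeOH then frees 4.

**Further compounds**

F1 | step 7 | (3R)-chroman-3-yl chloromethanesulfonate of 12 | CC1(C)[C@H](OS(=O)(=O)CCl)Cc2c(OC(=O)C(C)(C)C)cc(OC(=O)C(C)(C)C)c(C(=O)[C@@H](C)CC)c2O1
F2 | step 7 | (2S)-2-(2-hydroxypropan-2-yl)-7-[(2S)-2-methylbutanoyl]-2,3-dihydrobenzofuran-4,6-diyl dipivalate | CC(C)(O)[C@@H]1Cc2c(OC(=O)C(C)(C)C)cc(OC(=O)C(C)(C)C)c(C(=O)[C@@H](C)CC)c2O1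
F3 | step 11 | 5-[(dimethylamino)methyl] derivative of 16 | C=C(C)[C@@H]1Cc2c(O)c(CN(C)C)c(O)c(C(=O)[C@@H](C)CC)c2O1
F4 | step 1 | 1,3,5-tris(methoxymethoxy)benzene | COCOc1cc(OCOC)cc(OCOC)c1
F5 | step 1 | (S)-N-methoxy-N,2-dimethylbutanamide | CON(C)C(=O)[C@@H](C)CC
F6 | step 1 | (2S)-2-methyl-1-[2,4,6-tris(methoxymethoxy)phenyl]butan-1-one | COCOc1cc(OCOC)c(C(=O)[C@@H](C)CC)c(OCOC)c1
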